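The dihydropyranone ring (O1, C2, C3, C4, C4a, C8a) is cut at C3–C4 and O1–C8a, which uncovers its β-alkoxy ketone O1–C2–C3–C4(=O) as (S)-propylene oxide joined to an acyl carbon of reversed polarity. The precursor is a flat fluoroarene: the 1,3-dithiane of 2-fluoro-4,6-dimethoxy-3-methylbenzaldehyde. In one flask its lithio derivative opens the epoxide at CH2 (C3–C4) and the alkoxide released displaces the ortho fluoride (O1–C8a), giving the chroman with C2 taken from the chiral pool and C4 masked. Unmasking, demethylation, C6 prenylation and a catalyst-controlled dearomatising geranylation at C8 then complete the carbocycle.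

Key step: step 4

Remark on numbering: chromane numbering is used throughout (O1, C2, C3, C4, C4a, C5, C6, C7, C8, C8a), also for the arene carbons that become these atoms. The target is the (2S,8R) isomer.

Remark on the chemistry: the ligand in step 8 has to lead to the 8R face; both antipodes of the ligand are catalogue compounds, and the sense of induction is to be established on the first run.

Step 1
Reactants: 1 2-fluoro-4,6-dimethoxybenzaldehyde
Product: 2 1-fluoro-3,5-dimethoxy-2-methylbenzene
Conditions: Et3SiH (3 equiv), TFA, CH2Cl2, 0 °C → rt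
Reagents that add atoms: none
Why: Ionic hydrogenation, in which the electron-rich aldehyde is reduced through the dimethoxy-stabilised benzylic cation to the methyl group by hydride transfer from the silane, while the aryl fluoride and the methyl ethers are inert.

Step 2
Reactants: 2 1-fluoro-3,5-dimethoxy-2-methylbenzene
Product: 3 2-fluoro-4,6-dimethoxy-3-methylbenzaldehyde
Conditions: POCl3, DMF, 0 → 70 °C; then aq. NaOAc
Reagents that add atoms: N,N-dimethylformamide CN(C)C=O; water O
Why: Vilsmeier–Haack formylation should occur at the ring carbon that is para to one methoxy group, ortho to the other and flanked only by the small fluorine, and not at the more crowded carbon between the two methoxy groups, as is usual for 5-substituted 1,3-dimethoxybenzenes.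

Step 3
Reactants: 3 2-fluoro-4,6-dimethoxy-3-methylbenzaldehyde; 4 propane-1,3-dithiol
Product: 5 2-(2-fluoro-4,6-dimethoxy-3-methylphenyl)-1,3-dithiane
Conditions: BF3·OEt2 (cat.), CH2Cl2, 0 °C → rt
Reagents that add atoms: none
Why: Lewis-acid-catalysed dithioacetalisation of an aryl aldehyde, which turns the future C4 into a carbon that can be deprotonated.

Step 4
Reactants: 5 2-(2-fluoro-4,6-dimethoxy-3-methylphenyl)-1,3-dithiane; 6 (S)-2-methyloxirane
Product: 9 (S)-5,7-dimethoxy-2,8-dimethylspiro[chromane-4,2'-[1,3]dithiane], via lithiated dithiane 7 (not isolated), via lithium alkoxide 8 (not isolated)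
Conditions: n-BuLi, THF, −78 → −30 °C; then 6, −78 °C → rt; then DMPU, 65 °C (one flask)
Reagents that add atoms: none
Why: n-BuLi removes the C–H of the dithiane (Corey–Seebach polarity reversal of the future carbonyl carbon C4) to give 7, which opens (S)-2-methyloxirane by SN2 attack at its unsubstituted CH2 and so forms C3–C4 between two carbons that are both electrophilic in their natural polarity. The lithium alkoxide 8 released in that event then attacks the fluorine-bearing arene carbon C8a in an intramolecular SNAr (addition–elimination through a Meisenheimer-type anion, with lithium assisting the loss of fluoride), which forms O1–C8a. The closest known reaction types are the alkylation of 2-aryl-2-lithio-1,3-dithianes with terminal epoxides and the alkoxide SNAr cyclisation of ortho-fluoroaryl alkanols to chromans, here run in one flask. The pyran ring closes in the 6-exo-trig mode, helped by the geminal disubstitution at the spiro carbon. No stereocentre is created: C2 is the carbinol carbon of the epoxide, which is not touched by attack at CH2, so its S configuration is carried over, and with C4 masked it cannot be lost by retro-oxa-Michael opening. The step needs deprotonation at the dithiane and not at the arene (no hydrogen is left ortho to fluorine, so no aryne can form, and the dithiane C–H is the most acidic site at low temperature), epoxide opening at the terminus (steric control) and displacement of the single fluoride, all of which the substitution pattern of 5 secures.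

Step 5
Reactants: 9 (S)-5,7-dimethoxy-2,8-dimethylspiro[chromane-4,2'-[1,3]dithiane]
Product: 10 (S)-5,7-dimethoxy-2,8-dimethylchroman-4-one
Conditions: MeI, CaCO3, MeCN/H2O (9:1), 45 °C
Reagents that add atoms: water O
Why: Alkylative dethioacetalisation, in which S-methylation makes a sulfonium leaving group, the electron-rich aryl ring assists ionisation to the thionium ion and water delivers the carbonyl oxygen under buffered, non-oxidising conditions that leave the arene and the C2 stereocentre untouched.

Step 6
Reactants: 10 (S)-5,7-dimethoxy-2,8-dimethylchroman-4-one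
Product: 11 (S)-5,7-dihydroxy-2,8-dimethylchroman-4-one
Conditions: BBr3, CH2Cl2, −78 °C → rt
Reagents that add atoms: none
Why: Lewis-acid ether cleavage by bromide attack on the O-methyl carbons of the boron-complexed ethers (the C5 ether assisted by chelation to the C4 carbonyl), which is faster than attack at the secondary C2 of the ring ether, a weakly basic vinylogous ester oxygen, so that C2 should keep its configuration.

Step 7
Reactants: 11 (S)-5,7-dihydroxy-2,8-dimethylchroman-4-one; 12 3-methylbut-2-en-1-yl acetate (prenyl acetate)
Product: 13 (S)-5,7-dihydroxy-2,8-dimethyl-6-(3-methylbut-2-en-1-yl)chroman-4-one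
Conditions: Pd(PPh3)4 (5 mol %), Et3N, THF, rt
Reagents that add atoms: none
Why: Tsuji–Trost allylation of the phenoxide of 11 by the π-prenyl palladium cation at its unsubstituted terminus, in which C6 is the only ring carbon that can be alkylated with retention of aromaticity and any O7 prenyl ether formed is re-ionised by zerovalent palladium and funnelled to the C-prenyl product.

Step 8
Reactants: 13 (S)-5,7-dihydroxy-2,8-dimethyl-6-(3-methylbut-2-en-1-yl)chroman-4-one; 14 (2E)-3,7-dimethylocta-2,6-dien-1-yl acetate (geranyl acetate)
Product: 15 (2S,8R)-8-[(2E)-3,7-dimethylocta-2,6-dien-1-yl]-5-hydroxy-2,8-dimethyl-6-(3-methylbut-2-en-1-yl)-2,3-dihydro-4H-chromene-4,7(8H)-dione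
Conditions: Pd2(dba)3·CHCl3 (2.5 mol %), DACH-phenyl ligand N,N'-(trans-cyclohexane-1,2-diyl)bis[2-(diphenylphosphanyl)benzamide] (7.5 mol %, the enantiomer that gives the required C8 configuration), Et3N (1 equiv), CH2Cl2, 0 °C → rt
Reagents that add atoms: none
Why: Palladium-catalysed asymmetric allylic dearomatisation, in which the 7-phenoxide of 13 (the 5-OH stays chelated to the C4 carbonyl) attacks the CH2 terminus of the π-geranyl palladium complex through C8, which is less hindered than the prenyl-bearing C6, to give the linear E-geranyl group and the cyclohexadienone, while the C8 stereocentre is set by the chiral ligand, which differentiates the two faces of the planar phenoxide with little influence from the remote C2 centre.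

Compound list
1 | 2-fluoro-4,6-dimethoxybenzaldehyde | COc1cc(OC)c(C=O)c(F)c1 | starting material
2 | 1-fluoro-3,5-dimethoxy-2-methylbenzene | COc1cc(OC)c(C)c(F)c1 | intermediate
3 | 2-fluoro-4,6-dimethoxy-3-methylbenzaldehyde | COc1cc(OC)c(C=O)c(F)c1C | intermediate
4 | propane-1,3-dithiol | SCCCS | starting material
5 | 2-(2-fluoro-4,6-dimethoxy-3-methylphenyl)-1,3-dithiane | COc1cc(OC)c(C2SCCCS2)c(F)c1C | intermediate
6 | (S)-2-methyloxirane ((S)-propylene oxide) | C[C@H]1CO1 | starting material
7 | 2-lithio-2-(2-fluoro-4,6-dimethoxy-3-methylphenyl)-1,3-dithiane (lithiated dithiane, formed in the flask) | COc1cc(OC)c(C2([Li])SCCCS2)c(F)c1C | intermediate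
8 | lithium (S)-1-[2-(2-fluoro-4,6-dimethoxy-3-methylphenyl)-1,3-dithian-2-yl]propan-2-olate (lithium alkoxide, formed in the flask) | C[C@H](O[Li])CC1(SCCCS1)c1c(OC)cc(OC)c(C)c1F | intermediate
9 | (S)-5,7-dimethoxy-2,8-dimethylspiro[chromane-4,2'-[1,3]dithiane] | C[C@H]1CC2(SCCCS2)c2c(OC)cc(OC)c(C)c2O1 | intermediate
10 | (S)-5,7-dimethoxy-2,8-dimethylchroman-4-one | C[C@H]1CC(=O)c2c(OC)cc(OC)c(C)c2O1 | intermediate
11 | (S)-5,7-dihydroxy-2,8-dimethylchroman-4-one | C[C@H]1CC(=O)c2c(O)cc(O)c(C)c2O1 | intermediate
12 | 3-methylbut-2-en-1-yl acetate (prenyl acetate) | CC(C)=CCOC(C)=O | starting material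
13 | (S)-5,7-dihydroxy-2,8-dimethyl-6-(3-methylbut-2-en-1-yl)chroman-4-one | C[C@H]1CC(=O)c2c(O)c(CC=C(C)C)c(O)c(C)c2O1 | intermediate
14 | (2E)-3,7-dimethylocta-2,6-dien-1-yl acetate (geranyl acetate) | CC(C)=CCC/C(C)=C/COC(C)=O | starting material
15 | (2S,8R)-8-[(2E)-3,7-dimethylocta-2,6-dien-1-yl]-5-hydroxy-2,8-dimethyl-6-(3-methylbut-2-en-1-yl)-2,3-dihydro-4H-chromene-4,7(8H)-dione | CC(C)=CCC/C(C)=C/C[C@@]1(C)C(=O)C(CC=C(C)C)=C(O)C2=C1O[C@@H](C)CC2=O | target

Total step count: 8. Longest linear sequence: 8 steps (1 → 15).

Steps most likely to fail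

1. Step 8. The palladium allyl may attack the prenyl-bearing C6 or the phenoxide oxygen instead of C8, the facial discrimination may be poor, and the acidic product may be alkylated a second time. The fallback sets out from 11 and comes back at 15; it blocks C6 and introduces the prenyl group last. Bromination of 11 at its only free ring carbon (NBS, MeCN, 0 °C) gives (S)-6-bromo-5,7-dihydroxy-2,8-dimethylchroman-4-one F1. The same palladium/ligand system (ligand of the appropriate hand) with 14 can then dearomatise only at the methyl-bearing C8 and gives (2S,8R)-6-bromo-8-[(2E)-3,7-dimethylocta-2,6-dien-1-yl]-5-hydroxy-2,8-dimethyl-2,3-dihydro-4H-chromene-4,7(8H)-dione F2. The bromine on the enolised 1,3-dione is removed reductively (Zn, AcOH, THF, 0 °C) to give (2S,8R)-8-[(2E)-3,7-dimethylocta-2,6-dien-1-yl]-5-hydroxy-2,8-dimethyl-2,3-dihydro-4H-chromene-4,7(8H)-dione F3. Tsuji–Trost C-prenylation of F3 at C6–H with 12 (Pd(PPh3)4, Et3N, THF) then gives 15.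

2. Step 4. Displacement of the unactivated fluoride by the lithium alkoxide may be too slow, so that the sequence stops at the open-chain stage or the anion decomposes on heating; metalation of the arene may also compete with deprotonation of the dithiane. The fallback sets out from 5 and comes back at 10; it moves the ring closure to a carbonyl-activated substrate. Compound 5 is lithiated and alkylated with 6 as before but quenched cold (aq. NH4Cl) to isolate (S)-1-[2-(2-fluoro-4,6-dimethoxy-3-methylphenyl)-1,3-dithian-2-yl]propan-2-ol F4. Hydrolysis of the dithiane (MeI, CaCO3, aq. MeCN) gives (S)-1-(2-fluoro-4,6-dimethoxy-3-methylphenyl)-3-hydroxybutan-1-one F5, in which the ortho acyl group activates the fluoride. Mild base (K2CO3, DMF, rt) should then close the ring by SNAr to give 10.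

3. Step 7. Alkylation may take place at oxygen and stay there, or a second prenyl group may add at C8 with dearomatisation. The fallback sets out from 11 and comes back at 13; it replaces direct C-alkylation by O-alkylation and rearrangement. Prenyl bromide with K2CO3 in acetone alkylates the non-chelated 7-OH to give (S)-5-hydroxy-2,8-dimethyl-7-[(3-methylbut-2-en-1-yl)oxy]chroman-4-one F6. Montmorillonite K10 in CH2Cl2 then promotes the [1,3] O→C shift of the prenyl group to the only free ortho carbon, C6, to give 13.

Further compounds
F1 | step 8 | (S)-6-bromo-5,7-dihydroxy-2,8-dimethylchroman-4-one | C[C@H]1CC(=O)c2c(O)c(Br)c(O)c(C)c2O1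
F2 | step 8 | (2S,8R)-6-bromo-8-[(2E)-3,7-dimethylocta-2,6-dien-1-yl]-5-hydroxy-2,8-dimethyl-2,3-dihydro-4H-chromene-4,7(8H)-dione | CC(C)=CCC/C(C)=C/C[C@@]1(C)C(=O)C(Br)=C(O)C2=C1O[C@@H](C)CC2=O
F3 | step 8 | (2S,8R)-8-[(2E)-3,7-dimethylocta-2,6-dien-1-yl]-5-hydroxy-2,8-dimethyl-2,3-dihydro-4H-chromene-4,7(8H)-dione | CC(C)=CCC/C(C)=C/C[C@@]1(C)C(=O)C=C(O)C2=C1O[C@@H](C)CC2=O
F4 | step 4 | (S)-1-[2-(2-fluoro-4,6-dimethoxy-3-methylphenyl)-1,3-dithian-2-yl]propan-2-ol | C[C@H](O)CC1(SCCCS1)c1c(OC)cc(OC)c(C)c1F
F5 | step 4 | (S)-1-(2-fluoro-4,6-dimethoxy-3-methylphenyl)-3-hydroxybutan-1-one | C[C@H](O)CC(=O)c1c(OC)cc(OC)c(C)c1F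
F6 | step 7 | (S)-5-hydroxy-2,8-dimethyl-7-[(3-methylbut-2-en-1-yl)oxy]chroman-4-one | C[C@H]1CC(=O)c2c(O)cc(OCC=C(C)C)c(C)c2O1
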